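**Strategy.** The piperidine is disconnected at N1–C6: ring carbons C3, C4, C5 and C6 are the four carbons of a 2,5-disubstituted furan, and C2 with its methyl is the furan's exocyclic nitrogen-bearing carbon, set as the (S)-tosylamide by a sulfinyl-ketimine reduction. One oxidation with NBS (aza-Achmatowicz rearrangement) dearomatises the furan, forms N1–C6, closes the six-membered ring and delivers C3 as a ketone and C6 as an N-sulfonyl hemiaminal. The precursor is (S)-N-tosyl-1-[5-(dodec-11-enyl)furan-2-yl]ethylamine, whose terminal alkene is the masked C11′ ketone. The C2 methyl then directs two hydride deliveries (C6, C3), and a Mitsunobu reaction attaches the ferulate with inversion at C3.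

Key step: step 5

Remark: the target is treated as the neutral free base; by CIP analysis it is (2S,3R,6S), with the C2 methyl trans to both the C3 ferulate oxygen and the C6 chain, and the chain is 11-oxododecyl (ketone at C11′).

**Step 1**
Reactants: 1 furan; 2 12-bromododec-1-ene
Product: 4 2-(dodec-11-en-1-yl)furan, via 2-furyllithium 3 (not isolated)
Conditions: n-BuLi, THF, −78 → 0 °C; then 2, 0 °C → rt
Reagents that add atoms: none
Why: Furan is deprotonated at C2 by n-BuLi and 2-furyllithium 3 is alkylated by the primary bromide in an SN2 reaction (lithiation–alkylation of a heteroarene); an excess of furan suppresses 2,5-dialkylation and the remote terminal alkene is inert to both reagents.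

**Step 2**
Reactants: 4 2-(dodec-11-en-1-yl)furan; 5 N-methoxy-N-methylacetamide
Product: 7 1-[5-(dodec-11-en-1-yl)furan-2-yl]ethan-1-one, via 5-alkyl-2-furyllithium 6 (not isolated)
Conditions: n-BuLi, THF, −78 → 0 °C; then 5, −78 → 0 °C
Reagents that add atoms: none
Why: The remaining α-position (C5) of the 2-alkylfuran is lithiated and the aryllithium 6 is acylated by the N-methoxy-N-methylamide, whose chelated tetrahedral adduct collapses only on work-up so that no tertiary alcohol forms (Weinreb ketone synthesis).

**Step 3**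
Reactants: 7 1-[5-(dodec-11-en-1-yl)furan-2-yl]ethan-1-one; 8 (S)-2-methylpropane-2-sulfinamide
Product: 10 (S)-N-[(1S)-1-[5-(dodec-11-en-1-yl)furan-2-yl]ethyl]-2-methylpropane-2-sulfinamide, via sulfinyl ketimine 9 (not isolated)
Conditions: Ti(OEt)4, THF, 65 °C; then NaBH4, −48 °C → rt
Reagents that add atoms: none
Why: Ti(OEt)4 drives condensation to the (E)-N-sulfinyl ketimine 9 and NaBH4 reduces it through a cyclic, sulfinyl-oxygen-coordinated transition state (diastereoselective sulfinyl-imine reduction), in which the (S)-sulfinyl group is expected to direct hydride to the face that makes the new carbon centre S, as in the aryl methyl ketimine series; any minor diastereomer is removable by chromatography.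

**Step 4**
Reactants: 10 (S)-N-[(1S)-1-[5-(dodec-11-en-1-yl)furan-2-yl]ethyl]-2-methylpropane-2-sulfinamide
Product: 12 N-[(1S)-1-[5-(dodec-11-en-1-yl)furan-2-yl]ethyl]-4-methylbenzenesulfonamide, via amine hydrochloride 11 (not isolated)
Conditions: HCl (4 M in 1,4-dioxane), MeOH, 0 °C → rt, evaporate; then TsCl, Et3N, CH2Cl2, 0 °C → rt
Reagents that add atoms: 4-methylbenzenesulfonyl chloride (TsCl), Cc1ccc(cc1)S(=O)(=O)Cl
Why: HCl in methanol cleaves the S–N bond of the sulfinamide without touching the C–N stereocentre (acidic sulfinamide solvolysis) and the amine salt 11 is sulfonylated on nitrogen with TsCl and base, giving the acidic N–H nucleophile that the key step requires.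

**Step 5 (key step)**
Reactants: 12 N-[(1S)-1-[5-(dodec-11-en-1-yl)furan-2-yl]ethyl]-4-methylbenzenesulfonamide
Product: 14 (2S,6R)-6-(dodec-11-en-1-yl)-6-hydroxy-2-methyl-1-tosyl-1,6-dihydropyridin-3(2H)-one, via cis-ene-dione 13 (not isolated)
Conditions: NBS, NaHCO3, NaOAc, THF/H2O (4:1), 0 °C
Reagents that add atoms: water, O
Why: NBS brominates the electron-rich 2,5-dialkylfuran at an α-carbon, water adds to the resulting cation, and loss of HBr opens the ring to the cis-ene-1,4-dione 13. The sulfonamide nitrogen then adds to the chain-side C6 ketone in a 6-exo-trig closure that forms N1–C6 and the dihydropyridinone ring; this is the aza-Achmatowicz rearrangement, the nitrogen version of the oxidative ring expansion of furfuryl alcohols, and it is established for N-sulfonyl furfurylamines. C2 is not involved and keeps its S configuration, while the new C6 hemiaminal centre is set under thermodynamic control by ring–chain equilibration; the anomer with the hydroxyl axial and cis to the axial C2 methyl is expected (anomeric effect, A(1,3) strain with the sulfonyl group), and this centre is removed again in step 6. The step needs the furan to be oxidised in preference to the terminal alkene, the cis alkene geometry to be kept and C2 not to epimerise; the far higher nucleophilicity of the furan toward one equivalent of NBS at 0 °C and the NaHCO3/NaOAc buffer, which removes HBr, should secure all three.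

**Step 6**
Reactants: 14 (2S,6R)-6-(dodec-11-en-1-yl)-6-hydroxy-2-methyl-1-tosyl-1,6-dihydropyridin-3(2H)-one
Product: 15 (2S,6S)-6-(dodec-11-en-1-yl)-2-methyl-1-tosyl-1,6-dihydropyridin-3(2H)-one
Conditions: Et3SiH, BF3·OEt2, CH2Cl2, −78 → −40 °C
Reagents that add atoms: none
Why: BF3·OEt2 ionises the tertiary hemiaminal to an N-sulfonyliminium ion that Et3SiH reduces (ionic hydrogenation of an N,O-hemiaminal); A(1,3) strain with the sulfonyl group holds the C2 methyl pseudoaxial, and hydride is expected to add to C6 along the axial, chair-like trajectory on the methyl face, which places the C6 chain trans to the C2 methyl (6S).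

**Step 7**
Reactants: 15 (2S,6S)-6-(dodec-11-en-1-yl)-2-methyl-1-tosyl-1,6-dihydropyridin-3(2H)-one
Product: 16 (2S,6S)-6-(dodec-11-en-1-yl)-2-methyl-1-tosylpiperidin-3-one
Conditions: LiBH(s-Bu)3, THF, −78 °C
Reagents that add atoms: none
Why: LiBH(s-Bu)3 adds hydride in a conjugate (1,4) sense to the β-unsubstituted cyclic enone, whose carbonyl is shielded by the C2 methyl and the sulfonamide, and the C3–C4 enolate is protonated on work-up to the saturated ketone (conjugate reduction with a hindered borohydride); the terminal alkene is inert and C2 is not enolised, so both stereocentres are kept.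

**Step 8**
Reactants: 16 (2S,6S)-6-(dodec-11-en-1-yl)-2-methyl-1-tosylpiperidin-3-one
Product: 17 (2S,3S,6S)-6-(dodec-11-en-1-yl)-2-methyl-1-tosylpiperidin-3-ol
Conditions: LiBH(s-Bu)3, THF, −78 → −40 °C
Reagents that add atoms: none
Why: Reduction of the ketone with the same bulky borohydride (diastereoselective ketone reduction) should deliver hydride to C3 from the face opposite the C2 methyl, which A(1,3) strain with the sulfonyl group holds axial, so that the hydroxyl ends up cis to the methyl (3S).

**Step 9**
Reactants: 17 (2S,3S,6S)-6-(dodec-11-en-1-yl)-2-methyl-1-tosylpiperidin-3-ol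
Product: 18 (2S,3S,6S)-6-(dodec-11-en-1-yl)-2-methylpiperidin-3-ol
Conditions: NaC10H8 (sodium naphthalenide), DME, −78 °C
Reagents that add atoms: none
Why: The naphthalene radical anion transfers electrons to the arenesulfonyl group and cleaves the N–S bond (reductive desulfonylation of a sulfonamide); at −78 °C the isolated terminal alkene and the three stereocentres are untouched, and the step is placed here because no carbonyl group or ester is yet present.

**Step 10**
Reactants: 18 (2S,3S,6S)-6-(dodec-11-en-1-yl)-2-methylpiperidin-3-ol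
Product: 19 tert-butyl (2S,3S,6S)-6-(dodec-11-en-1-yl)-3-hydroxy-2-methylpiperidine-1-carboxylate
Conditions: Boc2O, Et3N, THF, 60 °C
Reagents that add atoms: di-tert-butyl dicarbonate (Boc2O), CC(C)(C)OC(=O)OC(=O)OC(C)(C)C
Why: The secondary amine is acylated by Boc2O (carbamate protection); the α,α′-disubstituted nitrogen needs warming, but without an acyl-transfer catalyst the secondary alcohol should stay free, and the carbamate is chosen because acid removes it at the end without harming the ferulate.

**Step 11**
Reactants: 19 tert-butyl (2S,3S,6S)-6-(dodec-11-en-1-yl)-3-hydroxy-2-methylpiperidine-1-carboxylate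
Product: 20 tert-butyl (2S,3S,6S)-3-hydroxy-2-methyl-6-(11-oxododecyl)piperidine-1-carboxylate
Conditions: PdCl2 (cat.), CuCl, O2 (1 atm), DMF/H2O (7:1), rt
Reagents that add atoms: water, O
Why: Tsuji–Wacker oxidation: divalent palladium activates the terminal alkene for Markovnikov attack of water, β-hydride elimination gives the methyl ketone, and CuCl/O2 reoxidises zerovalent palladium; the carbamate and the secondary alcohol are tolerated, and the oxidation is run before the esterification so that the electron-rich phenol never meets the copper/oxygen medium.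

**Step 12**
Reactants: 20 tert-butyl (2S,3S,6S)-3-hydroxy-2-methyl-6-(11-oxododecyl)piperidine-1-carboxylate; 21 ferulic acid
Product: 22 tert-butyl (2S,3R,6S)-3-{[(2E)-3-(4-hydroxy-3-methoxyphenyl)prop-2-enoyl]oxy}-2-methyl-6-(11-oxododecyl)piperidine-1-carboxylate
Conditions: PPh3, DIAD, THF, 0 °C → rt
Reagents that add atoms: none
Why: Mitsunobu esterification: PPh3/DIAD convert the C3 hydroxyl into an alkoxyphosphonium leaving group that the ferulate anion displaces in an SN2 reaction from the face opposite the C2 methyl, inverting the 2,3-cis alcohol (3S) to the 2,3-trans ester (3R); the far more acidic carboxylic acid is engaged in preference to the phenol, as in known Mitsunobu esterifications of unprotected phenolic acids.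

**Step 13**
Reactants: 22 tert-butyl (2S,3R,6S)-3-{[(2E)-3-(4-hydroxy-3-methoxyphenyl)prop-2-enoyl]oxy}-2-methyl-6-(11-oxododecyl)piperidine-1-carboxylate
Product: 23 (2S,3R,6S)-2-methyl-6-(11-oxododecyl)piperidin-3-yl (2E)-3-(4-hydroxy-3-methoxyphenyl)prop-2-enoate
Conditions: HCl (4 M in 1,4-dioxane), CH2Cl2, 0 °C → rt
Reagents that add atoms: none
Why: Acidolysis of the tert-butyl carbamate (Boc removal, with loss of 2-methylpropene and CO2) frees N1 and a bicarbonate work-up gives the free base; the cinnamate ester, the phenol, the ketone and the three stereocentres are stable to anhydrous HCl at room temperature.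

**Compound list**

1 | furan | c1ccoc1 | starting material
2 | 12-bromododec-1-ene | C=CCCCCCCCCCCBr | starting material
3 | 2-furyllithium | [Li]c1ccco1 | intermediate (not isolated)
4 | 2-(dodec-11-en-1-yl)furan | C=CCCCCCCCCCCc1ccco1 | intermediate
5 | N-methoxy-N-methylacetamide | CC(=O)N(C)OC | starting material
6 | [5-(dodec-11-en-1-yl)furan-2-yl]lithium | [Li]c1ccc(CCCCCCCCCCC=C)o1 | intermediate (not isolated)
7 | 1-[5-(dodec-11-en-1-yl)furan-2-yl]ethan-1-one | CC(=O)c1ccc(CCCCCCCCCCC=C)o1 | intermediate
8 | (S)-2-methylpropane-2-sulfinamide | CC(C)(C)[S@](=O)N | starting material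
9 | (S)-N-[(1E)-1-[5-(dodec-11-en-1-yl)furan-2-yl]ethylidene]-2-methylpropane-2-sulfinamide | C/C(=N\[S@@](=O)C(C)(C)C)c1ccc(CCCCCCCCCCC=C)o1 | intermediate (not isolated)
10 | (S)-N-[(1S)-1-[5-(dodec-11-en-1-yl)furan-2-yl]ethyl]-2-methylpropane-2-sulfinamide | C[C@H](N[S@@](=O)C(C)(C)C)c1ccc(CCCCCCCCCCC=C)o1 | intermediate
11 | (1S)-1-[5-(dodec-11-en-1-yl)furan-2-yl]ethan-1-amine hydrochloride | C[C@H](N)c1ccc(CCCCCCCCCCC=C)o1.Cl | intermediate (not isolated)
12 | N-[(1S)-1-[5-(dodec-11-en-1-yl)furan-2-yl]ethyl]-4-methylbenzenesulfonamide | C[C@H](NS(=O)(=O)c1ccc(C)cc1)c1ccc(CCCCCCCCCCC=C)o1 | intermediate (key-step precursor)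
13 | N-[(2S,4Z)-3,6-dioxooctadeca-4,17-dien-2-yl]-4-methylbenzenesulfonamide | C[C@H](NS(=O)(=O)c1ccc(C)cc1)C(=O)/C=C\C(=O)CCCCCCCCCCC=C | intermediate (not isolated)
14 | (2S,6R)-6-(dodec-11-en-1-yl)-6-hydroxy-2-methyl-1-tosyl-1,6-dihydropyridin-3(2H)-one, hydroxyl cis to the C2 methyl | O=C1C=C[C@](O)(CCCCCCCCCCC=C)N(S(=O)(=O)c2ccc(C)cc2)[C@H]1C | intermediate (key-step product)
15 | (2S,6S)-6-(dodec-11-en-1-yl)-2-methyl-1-tosyl-1,6-dihydropyridin-3(2H)-one | O=C1C=C[C@H](CCCCCCCCCCC=C)N(S(=O)(=O)c2ccc(C)cc2)[C@H]1C | intermediate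
16 | (2S,6S)-6-(dodec-11-en-1-yl)-2-methyl-1-tosylpiperidin-3-one | O=C1CC[C@H](CCCCCCCCCCC=C)N(S(=O)(=O)c2ccc(C)cc2)[C@H]1C | intermediate
17 | (2S,3S,6S)-6-(dodec-11-en-1-yl)-2-methyl-1-tosylpiperidin-3-ol | O[C@H]1CC[C@H](CCCCCCCCCCC=C)N(S(=O)(=O)c2ccc(C)cc2)[C@H]1C | intermediate
18 | (2S,3S,6S)-6-(dodec-11-en-1-yl)-2-methylpiperidin-3-ol | O[C@H]1CC[C@H](CCCCCCCCCCC=C)N[C@H]1C | intermediate
19 | tert-butyl (2S,3S,6S)-6-(dodec-11-en-1-yl)-3-hydroxy-2-methylpiperidine-1-carboxylate | O[C@H]1CC[C@H](CCCCCCCCCCC=C)N(C(=O)OC(C)(C)C)[C@H]1C | intermediate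
20 | tert-butyl (2S,3S,6S)-3-hydroxy-2-methyl-6-(11-oxododecyl)piperidine-1-carboxylate | O[C@H]1CC[C@H](CCCCCCCCCCC(C)=O)N(C(=O)OC(C)(C)C)[C@H]1C | intermediate
21 | ferulic acid, (2E)-3-(4-hydroxy-3-methoxyphenyl)prop-2-enoic acid | COc1cc(/C=C/C(=O)O)ccc1O | starting material
22 | tert-butyl (2S,3R,6S)-3-{[(2E)-3-(4-hydroxy-3-methoxyphenyl)prop-2-enoyl]oxy}-2-methyl-6-(11-oxododecyl)piperidine-1-carboxylate | COc1cc(/C=C/C(=O)O[C@@H]2CC[C@H](CCCCCCCCCCC(C)=O)N(C(=O)OC(C)(C)C)[C@H]2C)ccc1O | intermediate
23 | (2S,3R,6S)-2-methyl-6-(11-oxododecyl)piperidin-3-yl (2E)-3-(4-hydroxy-3-methoxyphenyl)prop-2-enoate | COc1cc(/C=C/C(=O)O[C@@H]2CC[C@H](CCCCCCCCCCC(C)=O)N[C@H]2C)ccc1O | target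

**Step count.** Total: 13 steps. Longest linear sequence: 13 steps (furan 1 to target 23); ferulic acid enters at step 12.

**Steps most likely to fail, with fallbacks**

Step 5 (key step). The electrophilic bromine source may also attack the terminal alkene (bromohydrin formation), or the cis-ene-dione may isomerise to the trans isomer before the nitrogen closes the ring, which would leave an open-chain product. The fallback changes the oxidant to singlet oxygen, which does not react with monosubstituted alkenes. Setting out from 12, sensitised photooxygenation (O2, 5,10,15,20-tetraphenylporphyrin, visible light, CH2Cl2, −78 °C) should give by [4+2] cycloaddition the furan endoperoxide F1. Dimethyl sulfide then reduces the O–O bond (−78 °C → rt), the resulting cis-ene-dione 13 closes as before, and the route is rejoined at 14.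

Step 6. Hydride delivery to the flat, cross-conjugated N-sulfonyliminium ion may show poor facial selectivity, or the ion may lose a proton (exocyclic ene-sulfonamide) or the sulfinate (aromatisation to a 3-hydroxypyridine) faster than it is reduced. The fallback reverses the order of the two reductions so that the iminium ion is generated in a saturated ring. Setting out from 14, MeOH, HC(OMe)3 and pyridinium p-toluenesulfonate should convert the hemiaminal into the methyl N,O-acetal F2. Conjugate reduction with LiBH(s-Bu)3 (THF, −78 °C) would give the saturated methoxy ketone F3. Et3SiH/BF3·OEt2 (CH2Cl2, −78 °C) would then reduce the N,O-acetal through a chair-like N-sulfonyliminium ion with the C2 methyl axial, for which axial hydride attack is the expected course, and the route is rejoined at 16.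

Step 12. Displacement at the hindered secondary centre may be slow, so that elimination to a ring alkene or O-alkylation of the free phenol competes. The fallback separates inversion from acylation. Setting out from 20, a Mitsunobu reaction with the smaller and more acidic 4-nitrobenzoic acid (PPh3, DIAD, toluene) should give the inverted 4-nitrobenzoate F4. Methanolysis (K2CO3, MeOH) would give the 2,3-trans alcohol F5. Carbodiimide esterification with retention (Steglich-type), using commercial 4-acetoxy-3-methoxycinnamic acid, N-(3-dimethylaminopropyl)-N′-ethylcarbodiimide hydrochloride and DMAP in CH2Cl2, would give the O-acetylferulate F6. Selective aminolysis of the aryl acetate with pyrrolidine (CH2Cl2, 0 °C) returns to the route at 22.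

**Further compounds**

F1 | step 5 | N-[(1S)-1-[4-(dodec-11-en-1-yl)-2,3,7-trioxabicyclo[2.2.1]hept-5-en-1-yl]ethyl]-4-methylbenzenesulfonamide (bridgehead configuration not defined) | C[C@H](NS(=O)(=O)c1ccc(C)cc1)C12OOC(CCCCCCCCCCC=C)(C=C1)O2
F2 | step 6 | (2S)-6-(dodec-11-en-1-yl)-6-methoxy-2-methyl-1-tosyl-1,6-dihydropyridin-3(2H)-one, drawn as the anomer with methoxy cis to the C2 methyl | O=C1C=C[C@](OC)(CCCCCCCCCCC=C)N(S(=O)(=O)c2ccc(C)cc2)[C@H]1C
F3 | step 6 | (2S)-6-(dodec-11-en-1-yl)-6-methoxy-2-methyl-1-tosylpiperidin-3-one, same anomer | O=C1CC[C@](OC)(CCCCCCCCCCC=C)N(S(=O)(=O)c2ccc(C)cc2)[C@H]1C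
F4 | step 12 | tert-butyl (2S,3R,6S)-2-methyl-3-[(4-nitrobenzoyl)oxy]-6-(11-oxododecyl)piperidine-1-carboxylate | O=C(O[C@@H]1CC[C@H](CCCCCCCCCCC(C)=O)N(C(=O)OC(C)(C)C)[C@H]1C)c1ccc(cc1)[N+](=O)[O-]
F5 | step 12 | tert-butyl (2S,3R,6S)-3-hydroxy-2-methyl-6-(11-oxododecyl)piperidine-1-carboxylate | O[C@@H]1CC[C@H](CCCCCCCCCCC(C)=O)N(C(=O)OC(C)(C)C)[C@H]1C
F6 | step 12 | tert-butyl (2S,3R,6S)-3-{[(2E)-3-(4-acetoxy-3-methoxyphenyl)prop-2-enoyl]oxy}-2-methyl-6-(11-oxododecyl)piperidine-1-carboxylate | COc1cc(/C=C/C(=O)O[C@@H]2CC[C@H](CCCCCCCCCCC(C)=O)N(C(=O)OC(C)(C)C)[C@H]2C)ccc1OC(C)=O
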